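**Assumption:** the target SMILES has no stereocentres, no E/Z-defined alkenes and a symmetric central ring (so no atropisomerism). It is achiral, so "single enantiomer" does not apply and no stereocontrol is needed.

## Retrosynthetic overview
1. Target ⇒ bis-MOM ether 11 by final acetal cleavage; the 6-OH on the benzofuran is carried unprotected.
2. The furan ring (the only ring formed) ⇒ domino Sonogashira / 5-endo-dig cyclisation of aryl alkyne 9 with 4-iodoresorcinol.
3. Alkyne 9 ⇒ aldehyde 7 by Ohira–Bestmann homologation.
4. Both prenyl groups ⇒ double Stille coupling on 2,6-dibromoaldehyde 5.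
5. Dibromide 5 ⇒ regioselective dibromination of MOM-protected 3,5-dihydroxybenzaldehyde.

## Route

**Step 1**
Reactants: 1, 3,5-dihydroxybenzaldehyde; 2, chloromethyl methyl ether (MOMCl)
Product: 3, 3,5-bis(methoxymethoxy)benzaldehyde
Conditions: MOMCl (3 equiv), i-Pr2NEt (4 equiv), CH2Cl2, 0 °C → rt
Reagents that add atoms: MOMCl, COCCl
Why: Williamson-type O-alkylation of both phenols; MOM survives NBS, Pd, K2CO3/MeOH and amine bases, and keeps the ring activated for bromination.

**Step 2**
Reactants: 3; 4, N-bromosuccinimide
Product: 5, 2,6-dibromo-3,5-bis(methoxymethoxy)benzaldehyde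
Conditions: NBS (2.1 equiv), MeCN, 0 °C → rt, dark
Reagents that add atoms: NBS, O=C1CCC(=O)N1Br
Why: electrophilic aromatic substitution; C2 and C6 are each para to one OMOM and ortho to the other, whereas C4 is flanked by two OMOM groups and is sterically disfavoured, which is the usual 2,6-dihalogenation pattern of 3,5-dialkoxyphenyl systems.

**Step 3**
Reactants: 5; 6, tributyl(3-methylbut-2-en-1-yl)stannane (2.6 equiv)
Product: 7, 3,5-bis(methoxymethoxy)-2,6-bis(3-methylbut-2-en-1-yl)benzaldehyde
Conditions: Pd(PPh3)4 (10 mol %), degassed DMF, 100 °C; aq. KF work-up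
Reagents that add atoms: prenyltributylstannane, CCCC[Sn](CCCC)(CCCC)CC=C(C)C
Why: double Stille (Migita–Kosugi) coupling; the ortho-CHO activates both C–Br bonds for oxidative addition, the stannane normally delivers the linear prenyl isomer, and neutral conditions tolerate the aldehyde and MOM ethers.

**Step 4**
Reactants: 7; 8, dimethyl (1-diazo-2-oxopropyl)phosphonate (Ohira–Bestmann reagent)
Product: 9, 3-ethynyl-1,5-bis(methoxymethoxy)-2,4-bis(3-methylbut-2-en-1-yl)benzene
Conditions: 8 (1.5 equiv), K2CO3 (2.5 equiv), MeOH/THF, 0 °C → rt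
Reagents that add atoms: Ohira–Bestmann reagent, COP(=O)(OC)C(=[N+]=[N-])C(C)=O (supplies the terminal alkyne carbon)
Why: Seyferth–Gilbert/Ohira–Bestmann homologation under mild base; MOM ethers and prenyl alkenes are inert, and the aldehyde is removed before any acid is used.

**Step 5**
Reactants: 9; 10, 4-iodoresorcinol (4-iodobenzene-1,3-diol, 1.2 equiv)
Product: 11, 2-[3,5-bis(methoxymethoxy)-2,6-bis(3-methylbut-2-en-1-yl)phenyl]-1-benzofuran-6-ol
Conditions: PdCl2(PPh3)2 (5 mol %), CuI (10 mol %), Et3N, degassed DMF, rt → 70 °C
Reagents that add atoms: none (all new atoms come from 10)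
Why: Sonogashira coupling at the unhindered alkyne terminus, then in-situ Cu/Pd-promoted 5-endo-dig hydroalkoxylation by the ortho-OH (heteroannulation). The OH para to iodine ends up at C6 of the benzofuran.

**Step 6**
Reactants: 11
Product: 12, Mulberrofuran V
Conditions: 3 M aq. HCl, MeOH, rt → 40 °C, stopped at full conversion
Reagents that add atoms: none
Why: acid-catalysed acetal hydrolysis of the two MOM ethers; under dilute, mild conditions this is faster than acid-mediated cyclisation of the ortho-prenyl phenols to chromans.

## Compound list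
1 | 3,5-dihydroxybenzaldehyde | O=Cc1cc(O)cc(O)c1 | starting material
2 | chloromethyl methyl ether (MOMCl) | COCCl | starting material (reagent)
3 | 3,5-bis(methoxymethoxy)benzaldehyde | O=Cc1cc(OCOC)cc(OCOC)c1 | intermediate
4 | N-bromosuccinimide | O=C1CCC(=O)N1Br | starting material (reagent)
5 | 2,6-dibromo-3,5-bis(methoxymethoxy)benzaldehyde | O=Cc1c(Br)c(OCOC)cc(OCOC)c1Br | intermediate
6 | tributyl(3-methylbut-2-en-1-yl)stannane | CCCC[Sn](CCCC)(CCCC)CC=C(C)C | starting material (reagent)
7 | 3,5-bis(methoxymethoxy)-2,6-bis(3-methylbut-2-en-1-yl)benzaldehyde | O=Cc1c(CC=C(C)C)c(OCOC)cc(OCOC)c1CC=C(C)C | intermediate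
8 | dimethyl (1-diazo-2-oxopropyl)phosphonate | COP(=O)(OC)C(=[N+]=[N-])C(C)=O | starting material (reagent)
9 | 3-ethynyl-1,5-bis(methoxymethoxy)-2,4-bis(3-methylbut-2-en-1-yl)benzene | C#Cc1c(CC=C(C)C)c(OCOC)cc(OCOC)c1CC=C(C)C | intermediate
10 | 4-iodoresorcinol (4-iodobenzene-1,3-diol) | Oc1ccc(I)c(O)c1 | starting material
11 | 2-[3,5-bis(methoxymethoxy)-2,6-bis(3-methylbut-2-en-1-yl)phenyl]-1-benzofuran-6-ol | CC(C)=CCc1c(OCOC)cc(OCOC)c(CC=C(C)C)c1-c1cc2ccc(O)cc2o1 | intermediate
12 | Mulberrofuran V, 5-(6-hydroxy-1-benzofuran-2-yl)-4,6-bis(3-methylbut-2-en-1-yl)benzene-1,3-diol (achiral) | CC(C)=CCc1c(O)cc(O)c(CC=C(C)C)c1-c1cc2ccc(O)cc2o1 | target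

## Summary
Total steps: 6. Longest linear sequence: 6 (1 → 3 → 5 → 7 → 9 → 11 → 12; compound 10 is purchased).

Steps most likely to fail, each with a fallback that changes the approach:

1. **Step 3, double Stille prenylation.** Risks are the two di-ortho-substituted C–Br bonds, some branched (reverse-prenyl) product, and competing allylation of the aldehyde. Fallback: homologate 5 to the alkyne first and cap it as the TIPS-alkyne, then install the prenyls by double Br/Li exchange (t-BuLi, −78 °C), transmetalation to copper (CuBr·SMe2) and SN2 alkylation with prenyl bromide, followed by TBAF to reveal 9.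

2. **Step 5, domino Sonogashira/cyclisation.** Risks are the unprotected, electron-rich iodoresorcinol, Glaser dimerisation, and slow ring closure onto the alkyne carbon bearing the hindered aryl group. Fallback: split it into two stages. Couple 9 with 4-iodoresorcinol diacetate at rt to isolate the diaryl alkyne, then run a separate metal-free, base-mediated deacetylation and 5-endo-dig cyclisation (Cs2CO3, MeOH/DMF, heat). Avoid Au/Pt catalysts, which would trigger enyne cycloisomerisation with the ortho-prenyl groups.

3. **Step 6, MOM removal.** The risk is acid-induced closure of the ortho-prenyl phenols to 2,2-dimethylchromans. Fallback: change the protecting-group strategy from step 1 to TIPS ethers (TIPSCl, imidazole), which survive NBS, Stille and K2CO3/MeOH, so the final step becomes a non-acidic fluoride deprotection (TBAF/AcOH, THF, 0 °C).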